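**Plan**

- Retrosynthesis: the O4'–C(Me)2 bond of the 2,2-dimethyl-2H-pyran fused across C4'–C5' of ring B is cut first. This pyran lies beside the free 3'-OH, so it is a 5'-prenyl-3',4'-catechol less two hydrogens, and that catechol is the most easily oxidised part of the molecule.
- Then the pyranone ring C is opened at O1–C2 and the C2–C3 link is cut (retro-aldol), giving a prenylated acetophenone (ring A) and a prenylated benzaldehyde (ring B); the two aryl–prenyl bonds are cut last.
- Forward, ring A piece: nuclear C-prenylation of phloroacetophenone, then partial MOM protection. Ring B piece: propargylic etherification, semihydrogenation, aromatic Claisen rearrangement, MOM protection.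
- Claisen–Schmidt condensation joins the halves, iodine/DMSO closes ring C, acid frees the four phenols, and anodic oxidation with oxa-6π closure forms the dimethylpyran last.
- Stereochemistry: none to set. Only regiochemistry (prenyl at C8, not C6; closure onto O4') has to be secured.

Key step: step 10

Remark: the target has no stereocentre and no stereogenic double bond, so "single enantiomer" is taken to mean the compound as drawn. Prenyl = 3-methylbut-2-en-1-yl; MOM = methoxymethyl; flavone numbering (ring B primed) is used for the flavonoid compounds.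

**Route**

Step 1
Reactants: 1 2,4,6-trihydroxyacetophenone; 2 prenyl bromide (1-bromo-3-methylbut-2-ene)
Product: 3 2,4,6-trihydroxy-3-prenylacetophenone
Conditions: 2 (1.0 equiv), 10% aq. KOH, 0 °C to rt; acidify
Reagents that add atoms: none
Why: Nuclear C-alkylation of a phloroglucinol-type phenoxide, in which water hydrogen-bonds the oxygens so that the ring carbon between two oxygens attacks the allylic bromide; the two free ring positions of 1 are equivalent, so only one mono-C-prenyl product can form, and one equivalent of 2 limits over-alkylation.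

Step 2
Reactants: 3 2,4,6-trihydroxy-3-prenylacetophenone
Product: 4 2-hydroxy-4,6-bis(methoxymethoxy)-3-prenylacetophenone
Conditions: MOMCl (2.2 equiv), K2CO3, acetone, reflux
Reagents that add atoms: chloromethyl methyl ether (MOMCl), COCCl
Why: Williamson-type MOM ether formation, in which the unchelated 4-OH and the less hindered ortho hydroxyl react while the hydroxyl wedged between the acetyl and the prenyl group stays hydrogen-bonded and free; this is what later places the prenyl group at C8.

Step 3
Reactants: 5 3,4-dihydroxybenzaldehyde; 6 3-chloro-3-methylbut-1-yne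
Product: 7 3-hydroxy-4-[(2-methylbut-3-yn-2-yl)oxy]benzaldehyde
Conditions: 6 (1.3 equiv), K2CO3 (1.2 equiv), KI (cat.), CuI (cat.), acetone, 55 °C, N2
Reagents that add atoms: none
Why: Copper-assisted propargylic etherification of a phenoxide with a tertiary propargylic chloride; the 4-OH para to the formyl group is several pKa units more acidic than the 3-OH, so a slight excess of carbonate forms only the 4-phenoxide.

Step 4
Reactants: 7 3-hydroxy-4-[(2-methylbut-3-yn-2-yl)oxy]benzaldehyde
Product: 8 3-hydroxy-4-[(2-methylbut-3-en-2-yl)oxy]benzaldehyde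
Conditions: H2 (1 atm), Lindlar catalyst, quinoline, EtOAc, rt, stopped after 1 equiv H2
Reagents that add atoms: none
Why: Lindlar semihydrogenation, in which the poisoned palladium reduces the terminal alkyne to the alkene and stops there, leaving the aldehyde and the aryl ether untouched.

Step 5
Reactants: 8 3-hydroxy-4-[(2-methylbut-3-en-2-yl)oxy]benzaldehyde
Product: 9 3,4-dihydroxy-5-prenylbenzaldehyde
Conditions: o-xylene, 130 °C, N2
Reagents that add atoms: none
Why: Aromatic Claisen rearrangement, in which the [3,3] shift of the 1,1-dimethylallyl aryl ether (eased by the gem-dimethyl group) delivers the CH2 terminus to C5, the only ortho carbon that carries hydrogen, so the group arrives as a normal prenyl group and enolisation restores the catechol.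

Step 6
Reactants: 9 3,4-dihydroxy-5-prenylbenzaldehyde
Product: 10 3,4-bis(methoxymethoxy)-5-prenylbenzaldehyde
Conditions: MOMCl (3 equiv), K2CO3, acetone, reflux
Reagents that add atoms: chloromethyl methyl ether (MOMCl), COCCl
Why: Williamson-type MOM ether formation on both catechol hydroxyls, which makes the aldehyde stable to the strongly basic condensation that follows.

Step 7
Reactants: 4 2-hydroxy-4,6-bis(methoxymethoxy)-3-prenylacetophenone; 10 3,4-bis(methoxymethoxy)-5-prenylbenzaldehyde
Product: 11 (E)-1-[2-hydroxy-4,6-bis(methoxymethoxy)-3-prenylphenyl]-3-[3,4-bis(methoxymethoxy)-5-prenylphenyl]prop-2-en-1-one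
Conditions: KOH (aq.), EtOH, rt, 24–48 h
Reagents that add atoms: none
Why: Claisen–Schmidt (crossed aldol) condensation, in which the methyl ketone enolate of 4 adds to the non-enolisable aldehyde 10 and E1cB loss of water gives the conjugated E-enone; MOM ethers and prenyl groups are inert to hydroxide.

Step 8
Reactants: 11 (E)-1-[2-hydroxy-4,6-bis(methoxymethoxy)-3-prenylphenyl]-3-[3,4-bis(methoxymethoxy)-5-prenylphenyl]prop-2-en-1-one
Product: 12 5,7,3',4'-tetrakis(methoxymethoxy)-8,5'-diprenylflavone
Conditions: I2 (0.1 equiv), DMSO, 120 °C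
Reagents that add atoms: none
Why: Iodine-catalysed oxidative cyclisation of a 2'-hydroxychalcone (oxa-Michael closure, then iodination and loss of HI, with DMSO as terminal oxidant), in which only the one free hydroxyl, next to the ring A prenyl group, can close, fixing that group at C8; every oxygen beside a prenyl group is capped, so iodoetherification has no free phenol to use.

Step 9
Reactants: 12 5,7,3',4'-tetrakis(methoxymethoxy)-8,5'-diprenylflavone
Product: 13 5,7,3',4'-tetrahydroxy-8,5'-diprenylflavone (8,5'-diprenylluteolin)
Conditions: 3 M HCl/MeOH, 45 °C, short reaction time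
Reagents that add atoms: none
Why: Acid-catalysed acetal solvolysis (MOM removal) in methanol, run dilute, warm and briefly so that the trisubstituted prenyl double bonds are not protonated and no chroman forms.

Step 10
Reactants: 13 5,7,3',4'-tetrahydroxy-8,5'-diprenylflavone
Product: 16 5,7-dihydroxy-2-(8-hydroxy-2,2-dimethyl-2H-chromen-6-yl)-8-prenyl-4H-chromen-4-one (target CNP0256598.0), via ring B o-quinone 14 (not isolated), via ring B o-quinone methide 15 (not isolated)
Conditions: graphite-felt anode, Pt-wire cathode, undivided cell, constant potential about 0.1 V past the first anodic peak of 13 (from CV; expected near +0.5 V vs Ag/AgCl), n-Bu4NPF6 (0.1 M), 2,6-lutidine (3 equiv), MeCN/DMF 9:1, Ar, rt, until 13 is consumed (at least 2 F/mol); then 40 °C, 1 h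
Reagents that add atoms: none
Why: Proposed new method: at a carbon anode held just past the first anodic wave, the ring B catechol should lose two electrons and two protons to give o-quinone 14, and 2,6-lutidine should then shift one of the benzylic and allylic C1'' protons to O3', giving the vinylogous enol tautomer 15 with C4'=O and an exocyclic C5'=CH–CH=CMe2 unit. This 1-oxatriene (O=C4'–C5'=C1''–C2''=C3'') should close by a thermal disrotatory oxa-6π electrocyclisation that forms the O4'–C3'' bond and the six-membered 2H-pyran and restores aromatic ring B with 3'-OH free; the E isomer of 15 can return to 14 by the same proton shuttle, so only the Z isomer is drained, and any 14 reduced at the cathode simply returns to 13. The closest known reactions are anodic oxidation of catechols to o-quinones and the quinone-mediated (DDQ) dehydrogenative cyclisation of o-prenylphenols to 2,2-dimethylchromenes, which runs through the same quinone methide and oxa-6π closure; what is new is reaching that intermediate by tautomerising an electrogenerated o-quinone. No stereocentre is formed. The step needs site selectivity for ring B over the 7-OH/8-prenyl pair and no over-oxidation of the product's single ring B phenol; the applied potential secures both, because the chelated, carbonyl-conjugated ring A and a monophenol oxidise at clearly higher potential than a catechol. Closure can only occur onto O4', the one oxygen ortho to the 5'-prenyl group, and the non-nucleophilic medium keeps 14 from being trapped before it tautomerises.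

**Compound list**

1 | 2,4,6-trihydroxyacetophenone | CC(=O)c1c(O)cc(O)cc1O | starting material
2 | prenyl bromide (1-bromo-3-methylbut-2-ene) | CC(C)=CCBr | starting material
3 | 2,4,6-trihydroxy-3-prenylacetophenone | CC(=O)c1c(O)cc(O)c(CC=C(C)C)c1O | intermediate
4 | 2-hydroxy-4,6-bis(methoxymethoxy)-3-prenylacetophenone | CC(=O)c1c(OCOC)cc(OCOC)c(CC=C(C)C)c1O | intermediate
5 | 3,4-dihydroxybenzaldehyde | O=Cc1ccc(O)c(O)c1 | starting material
6 | 3-chloro-3-methylbut-1-yne | C#CC(C)(C)Cl | starting material
7 | 3-hydroxy-4-[(2-methylbut-3-yn-2-yl)oxy]benzaldehyde | O=Cc1ccc(OC(C)(C)C#C)c(O)c1 | intermediate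
8 | 3-hydroxy-4-[(2-methylbut-3-en-2-yl)oxy]benzaldehyde | O=Cc1ccc(OC(C)(C)C=C)c(O)c1 | intermediate
9 | 3,4-dihydroxy-5-prenylbenzaldehyde | O=Cc1cc(O)c(O)c(CC=C(C)C)c1 | intermediate
10 | 3,4-bis(methoxymethoxy)-5-prenylbenzaldehyde | O=Cc1cc(OCOC)c(OCOC)c(CC=C(C)C)c1 | intermediate
11 | (E)-1-[2-hydroxy-4,6-bis(methoxymethoxy)-3-prenylphenyl]-3-[3,4-bis(methoxymethoxy)-5-prenylphenyl]prop-2-en-1-one | COCOc1cc(OCOC)c(C(=O)/C=C/c2cc(OCOC)c(OCOC)c(CC=C(C)C)c2)c(O)c1CC=C(C)C | intermediate
12 | 5,7,3',4'-tetrakis(methoxymethoxy)-8,5'-diprenylflavone | COCOc1cc(OCOC)c2c(=O)cc(-c3cc(OCOC)c(OCOC)c(CC=C(C)C)c3)oc2c1CC=C(C)C | intermediate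
13 | 5,7,3',4'-tetrahydroxy-8,5'-diprenylflavone (8,5'-diprenylluteolin) | CC(C)=CCc1c(O)cc(O)c2c(=O)cc(-c3cc(O)c(O)c(CC=C(C)C)c3)oc12 | intermediate
14 | ring B o-quinone, 2-(3,4-dioxo-5-prenylcyclohexa-1,5-dien-1-yl)-5,7-dihydroxy-8-prenyl-4H-chromen-4-one | CC(C)=CCc1c(O)cc(O)c2c(=O)cc(C3=CC(=O)C(=O)C(CC=C(C)C)=C3)oc12 | intermediate (not isolated)
15 | ring B o-quinone methide, 5,7-dihydroxy-2-[(3Z)-5-hydroxy-3-(3-methylbut-2-en-1-ylidene)-4-oxocyclohexa-1,5-dien-1-yl]-8-prenyl-4H-chromen-4-one | CC(C)=CCc1c(O)cc(O)c2c(=O)cc(C3=C/C(=C/C=C(C)C)C(=O)C(O)=C3)oc12 | intermediate (not isolated)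
16 | 5,7-dihydroxy-2-(8-hydroxy-2,2-dimethyl-2H-chromen-6-yl)-8-prenyl-4H-chromen-4-one (CNP0256598.0) | CC(C)=CCc1c(O)cc(O)c2c(=O)cc(-c3cc(O)c4c(c3)C=CC(C)(C)O4)oc12 | target

**Step count**

Total: 10 steps. Longest linear sequence: 8 steps (5 to 16, steps 3–10); the ring A branch (1 to 4) adds 2 steps.

**Steps most likely to fail**

1. Step 10 (proposed new method). The electrogenerated o-quinone may be consumed by conjugate addition, dimerisation or further oxidation before the proton shift to the quinone methide, or that shift may be too slow with a weak base. The fallback uses known chemistry and makes the pyran before the flavone, by thermal rearrangement of the aryl 1,1-dimethylpropargyl ether. It sets out from 7. Heating 7 in N,N-diethylaniline at about 180 °C should give, by propargyl Claisen rearrangement, 1,5-hydrogen shift and oxa-6π closure at the only free ortho carbon, 8-hydroxy-2,2-dimethyl-2H-chromene-6-carbaldehyde F1. MOMCl/K2CO3 in acetone then gives 8-(methoxymethoxy)-2,2-dimethyl-2H-chromene-6-carbaldehyde F2. Claisen–Schmidt condensation of F2 with 4 (KOH, EtOH) gives the chalcone (E)-1-[2-hydroxy-4,6-bis(methoxymethoxy)-3-prenylphenyl]-3-[8-(methoxymethoxy)-2,2-dimethyl-2H-chromen-6-yl]prop-2-en-1-one F3. I2 (cat.)/DMSO at 120 °C gives 5,7-bis(methoxymethoxy)-2-[8-(methoxymethoxy)-2,2-dimethyl-2H-chromen-6-yl]-8-prenyl-4H-chromen-4-one F4. Methanolic HCl removes the three MOM groups, and the fallback comes back to the route at 16.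

2. Step 8. Iodine or the HI formed may add to or cyclise the two prenyl double bonds, or MOM groups may be lost at 120 °C so that freed phenols close onto the prenyl groups. The fallback builds ring C without an oxidant, through a 1,3-diketone (Baker–Venkataraman). It sets out from 10 and uses 4. Pinnick oxidation of 10 (NaClO2, NaH2PO4, excess 2-methylbut-2-ene, t-BuOH/H2O) gives 3,4-bis(methoxymethoxy)-5-prenylbenzoic acid F5. EDC·HCl/DMAP esterification with the phenol of 4 gives 2-acetyl-3,5-bis(methoxymethoxy)-6-prenylphenyl 3,4-bis(methoxymethoxy)-5-prenylbenzoate F6. KOH in pyridine at 50 °C moves the aroyl group from oxygen to the acetyl carbon and gives 1-[2-hydroxy-4,6-bis(methoxymethoxy)-3-prenylphenyl]-3-[3,4-bis(methoxymethoxy)-5-prenylphenyl]propane-1,3-dione F7. Methanolic HCl then cyclodehydrates through the free ortho hydroxyl and removes the four MOM groups in the same operation, so the fallback comes back to the route at 13 and passes by 11 and 12.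

3. Step 3. Etherification may occur at the wrong hydroxyl or at both, and substitution at the tertiary propargylic centre may be slow, with elimination of the chloride competing. The fallback makes the reverse-prenyl ether directly by palladium-catalysed decarboxylative allylic etherification (Tsuji–Trost type). It sets out from 5. tert-Butyl 2-methylbut-3-en-2-yl carbonate with Pd(PPh3)4 (cat.) in THF at 0 °C should transfer the 1,1-dimethylallyl group, at its tertiary terminus, to the more acidic 4-OH and give 8 directly. The fallback comes back to the route at 8, so steps 3 and 4 drop out; it makes no compound outside the list (F0).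

**Further compounds**

F1 | step 10 | 8-hydroxy-2,2-dimethyl-2H-chromene-6-carbaldehyde | O=Cc1cc(O)c2c(c1)C=CC(C)(C)O2
F2 | step 10 | 8-(methoxymethoxy)-2,2-dimethyl-2H-chromene-6-carbaldehyde | O=Cc1cc(OCOC)c2c(c1)C=CC(C)(C)O2
F3 | step 10 | (E)-1-[2-hydroxy-4,6-bis(methoxymethoxy)-3-prenylphenyl]-3-[8-(methoxymethoxy)-2,2-dimethyl-2H-chromen-6-yl]prop-2-en-1-one | COCOc1cc(OCOC)c(C(=O)/C=C/c2cc(OCOC)c3c(c2)C=CC(C)(C)O3)c(O)c1CC=C(C)C
F4 | step 10 | 5,7-bis(methoxymethoxy)-2-[8-(methoxymethoxy)-2,2-dimethyl-2H-chromen-6-yl]-8-prenyl-4H-chromen-4-one | COCOc1cc(OCOC)c2c(=O)cc(-c3cc(OCOC)c4c(c3)C=CC(C)(C)O4)oc2c1CC=C(C)C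
F5 | step 8 | 3,4-bis(methoxymethoxy)-5-prenylbenzoic acid | OC(=O)c1cc(OCOC)c(OCOC)c(CC=C(C)C)c1
F6 | step 8 | 2-acetyl-3,5-bis(methoxymethoxy)-6-prenylphenyl 3,4-bis(methoxymethoxy)-5-prenylbenzoate | CC(=O)c1c(OCOC)cc(OCOC)c(CC=C(C)C)c1OC(=O)c1cc(OCOC)c(OCOC)c(CC=C(C)C)c1
F7 | step 8 | 1-[2-hydroxy-4,6-bis(methoxymethoxy)-3-prenylphenyl]-3-[3,4-bis(methoxymethoxy)-5-prenylphenyl]propane-1,3-dione | COCOc1cc(OCOC)c(C(=O)CC(=O)c2cc(OCOC)c(OCOC)c(CC=C(C)C)c2)c(O)c1CC=C(C)C
F0 | step 3 | none | none
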